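Numbering (serrulatane) and abbreviation: C1 = ring CHMe, C4 = ring CH bearing C11, C5–C10 = arene (C6 CO2H, C7/C8 OH, C9 on C1, C10 on C4), C11 = CH(C18H2O), C15 = CHMe(C16H2O); TBS = tert-butyldimethylsilyl.
Cuts, last-made first: acetonide and acetates; C6–CO2H (ortho-metalation); C4–C10 of the carbocycle (arene opens an oxetane); oxetane C4–O–C18 back to a 1,3-diol and an Evans syn-aldol bond C4–C11; C1–C9 (redox-relay Heck); C13–C14 (Wittig).
Forward: the arene is bought as 2,2-dimethyl-1,3-benzodioxole, the chain is joined by the aldol, the diol is tied as a cis-oxetane, and the carbocycle C1–C4/C9/C10 closes last, before carboxylation and acetylation.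
Enabling feature: O18 sits 1,3 to C4, so the two aldol oxygens can form an oxetane; C10 is the only free carbon ortho to the tethered C9 and is para to O7, so the arene can only close the six-membered ring at C4.
Stereochemistry: C15 from methyl (R)-3-hydroxy-2-methylpropanoate; C1 from the PyrOx–palladium arylation; C11 and the C4–O centre from the (S)-benzyloxazolidinone aldol, C4 then being inverted in the ring closure.

Key step: step 11

Assumption: the sense of induction of the PyrOx ligand in step 2 is not asserted; the ligand antipode that gives the 4R aldehyde from the Z alkenol is used.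

Step 1
Reactants: 1 2,2-dimethyl-1,3-benzodioxole
Product: 4 (2,2-dimethyl-1,3-benzodioxol-4-yl)boronic acid, via 4-lithio-2,2-dimethyl-1,3-benzodioxole 2 (not isolated), via lithium aryltriisopropoxyborate 3 (not isolated)
Conditions: n-BuLi, TMEDA, THF, 0 °C to rt; B(Oi-Pr)3, −78 °C to rt; 1 M HCl, 0 °C
Reagents that add atoms: triisopropyl borate CC(C)OB(OC(C)C)OC(C)C; water O (B–OH oxygens on hydrolysis); n-butyllithium [Li]CCCC (Li in 2 and 3 only)
Why: Directed ortho-metalation next to a dioxole oxygen followed by borate trapping and hydrolysis is the standard entry to 2,3-dioxygenated arylboronic acids, and the two positions ortho to oxygen are equivalent.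

Step 2
Reactants: 4 (2,2-dimethyl-1,3-benzodioxol-4-yl)boronic acid; 5 (Z)-pent-3-en-1-ol
Product: 6 (R)-4-(2,2-dimethyl-1,3-benzodioxol-4-yl)pentanal
Conditions: Pd(MeCN)2(OTs)2 (cat.), Cu(OTf)2 (cat.), 4-tert-butyl-2-[5-(trifluoromethyl)pyridin-2-yl]-4,5-dihydrooxazole (PyrOx, antipode giving 4R), 3 Å MS, DMF, O2 (1 atm), rt
Reagents that add atoms: none
Why: Enantioselective redox-relay oxidative Heck arylation: the aryl–palladium species should add to the alkene carbon remote from the hydroxyl and palladium then walks along the chain by β-hydride elimination/reinsertion until the alcohol becomes the aldehyde, so C1 is set by the chiral PyrOx ligand in the migratory insertion.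

Step 3
Reactants: 7 methyl (R)-3-hydroxy-2-methylpropanoate
Product: 8 methyl (R)-3-[(tert-butyldimethylsilyl)oxy]-2-methylpropanoate
Conditions: TBSCl, imidazole, CH2Cl2, 0 °C to rt
Reagents that add atoms: tert-butyldimethylsilyl chloride CC(C)(C)[Si](C)(C)Cl
Why: Standard silylation of a primary alcohol, which leaves the chiral-pool stereocentre (future C15) untouched.

Step 4
Reactants: 8 methyl (R)-3-[(tert-butyldimethylsilyl)oxy]-2-methylpropanoate
Product: 9 (R)-3-[(tert-butyldimethylsilyl)oxy]-2-methylpropanal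
Conditions: i-Bu2AlH (1.05 equiv), CH2Cl2, −78 °C; aq. potassium sodium tartrate; used without storage
Reagents that add atoms: none
Why: Half-reduction of the ester through the tetrahedral aluminium hemiacetal that is stable at −78 °C should give the α-branched aldehyde without epimerisation.

Step 5
Reactants: 9 (R)-3-[(tert-butyldimethylsilyl)oxy]-2-methylpropanal; 10 (3-carboxypropyl)triphenylphosphonium bromide
Product: 12 (S,Z)-7-[(tert-butyldimethylsilyl)oxy]-6-methylhept-4-enoic acid, via carboxylate ylide 11 (not isolated)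
Conditions: 10, NaN(SiMe3)2 (2.1 equiv), THF, 0 °C; 9, −78 °C to rt; 1 M HCl to pH 3
Reagents that add atoms: sodium bis(trimethylsilyl)amide C[Si](C)(C)N([Na])[Si](C)(C)C (Na in 11 only)
Why: Wittig olefination with the non-stabilised carboxylate ylide joins C13 to C14 at low temperature, where the α-stereocentre of the aldehyde should be configurationally stable; the Z geometry is irrelevant after step 6.

Step 6
Reactants: 12 (S,Z)-7-[(tert-butyldimethylsilyl)oxy]-6-methylhept-4-enoic acid
Product: 13 (S)-7-[(tert-butyldimethylsilyl)oxy]-6-methylheptanoic acid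
Conditions: H2 (1 atm), Pt/C, EtOAc, rt
Reagents that add atoms: none
Why: Heterogeneous hydrogenation of the disubstituted alkene, with platinum chosen over palladium to suppress double-bond migration into the allylic C15 stereocentre.

Step 7
Reactants: 13 (S)-7-[(tert-butyldimethylsilyl)oxy]-6-methylheptanoic acid; 14 (S)-4-benzyl-1,3-oxazolidin-2-one
Product: 16 (S)-4-benzyl-3-[(S)-7-[(tert-butyldimethylsilyl)oxy]-6-methylheptanoyl]-1,3-oxazolidin-2-one, via mixed pivalic anhydride 15 (not isolated)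
Conditions: t-BuCOCl, Et3N, THF, −20 °C; then 14, LiCl, −20 °C to rt
Reagents that add atoms: pivaloyl chloride CC(C)(C)C(=O)Cl (acyl group in 15 only)
Why: N-acylation of the oxazolidinone through the mixed pivalic anhydride, which is attacked at its less hindered carbonyl under the mild LiCl/Et3N conditions.

Step 8
Reactants: 16 (S)-4-benzyl-3-[(S)-7-[(tert-butyldimethylsilyl)oxy]-6-methylheptanoyl]-1,3-oxazolidin-2-one; 6 (R)-4-(2,2-dimethyl-1,3-benzodioxol-4-yl)pentanal
Product: 18 (S)-4-benzyl-3-[(2S,3R,6R)-2-[(S)-5-[(tert-butyldimethylsilyl)oxy]-4-methylpentyl]-6-(2,2-dimethyl-1,3-benzodioxol-4-yl)-3-hydroxyheptanoyl]-1,3-oxazolidin-2-one, via Z-dibutylboron enolate 17 (not isolated)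
Conditions: n-Bu2BOTf, i-Pr2NEt, CH2Cl2, 0 °C; 6, −78 to 0 °C; pH 7 buffer, MeOH, H2O2, 0 °C
Reagents that add atoms: dibutylboron triflate CCCCB(CCCC)OS(=O)(=O)C(F)(F)F (Bu2B in 17 only)
Why: Evans syn-aldol: the Z-boron enolate reacts through a closed chair (Zimmerman–Traxler) transition state on the face opposite the benzyl group of the (S)-auxiliary, which sets C11 (2S) and the C4 carbinol (3R) in a 2,3-syn relationship.

Step 9
Reactants: 18 the syn-aldol imide
Product: 19 (2R,3R,6R)-2-[(S)-5-[(tert-butyldimethylsilyl)oxy]-4-methylpentyl]-6-(2,2-dimethyl-1,3-benzodioxol-4-yl)heptane-1,3-diol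
Conditions: LiBH4, H2O (1 equiv), THF, 0 °C
Reagents that add atoms: none
Why: Reductive cleavage of the imide by hydride attack at the exocyclic carbonyl gives the 1,3-diol (C18–OH, C4–OH) and returns the auxiliary without epimerising C11.

Step 10
Reactants: 19 the 1,3-diol
Product: 21 (2R,3R)-2-[(R)-3-(2,2-dimethyl-1,3-benzodioxol-4-yl)butyl]-3-[(S)-5-[(tert-butyldimethylsilyl)oxy]-4-methylpentyl]oxetane (cis), via primary mono-tosylate 20 (not isolated)
Conditions: n-BuLi (1.0 equiv), THF, 0 °C; TsCl (1.0 equiv), 0 °C; then KOt-Bu (1.1 equiv), 0 °C to rt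
Reagents that add atoms: p-toluenesulfonyl chloride Cc1ccc(cc1)S(=O)(=O)Cl (tosyl group in 20 only)
Why: Selective sulfonylation of the primary O18 followed by 4-exo-tet Williamson closure by the C4 alkoxide is the standard 1,3-diol-to-oxetane sequence and keeps the configuration at C4 and C11, giving the cis-2,3-disubstituted oxetane.

Step 11
Reactants: 21 the cis-oxetane
Product: 22 (6S,9R)-6-[(2S,6S)-1,7-bis[(tert-butyldimethylsilyl)oxy]-6-methylheptan-2-yl]-2,2,9-trimethyl-6,7,8,9-tetrahydronaphtho[1,2-d][1,3]dioxole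
Conditions: TBSOTf (1.3 equiv), 2,6-di-tert-butyl-4-methylpyridine (1.5 equiv), CH2Cl2, −78 to 0 °C
Reagents that add atoms: tert-butyldimethylsilyl triflate CC(C)(C)[Si](C)(C)OS(=O)(=O)C(F)(F)F
Why: Proposed new method: TBSOTf silylates the oxetane oxygen and the resulting strained silyloxetanium ion is opened at C4 from the rear by aromatic C10 (SN2-like, arene as nucleophile), after which the Wheland intermediate loses its proton to the hindered pyridine, so the tetralin forms with O18 already protected as the TBS ether. The closest known reaction types are the intramolecular Friedel–Crafts epoxide–arene cyclisation, which opens the epoxide with inversion, and the silyl triflate or BF3 promoted opening of oxetanes by carbon nucleophiles. The carbocycle C1–C2–C3–C4–C10–C9 closes in the 6-exo-tet mode. The only new stereocentre, C4, is controlled by the substrate: backside attack inverts the R-configured C4–O centre made in the aldol step to 4S, which places the side chain trans to the C1 methyl group, while C1, C11 and C15 are not involved. The step needs attack at C4 rather than at the primary oxetane carbon C18 and bond formation at C10 rather than at ipso-C9: the three-carbon tether lets the arene reach C4 through a six-membered transition state whereas C18 would require an eight-membered ring, and C10 is the only unsubstituted carbon ortho to the tether and is activated by the para oxygen O7. Rearrangement through a free secondary cation (hydride shift from C11) is not expected because the arene is held within bonding distance of the backside of C4 and the cation would be unstabilised.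

Step 12
Reactants: 22 the bis-silyl tetrahydronaphthodioxole
Product: 24 (6S,9R)-6-[(2S,6S)-1,7-bis[(tert-butyldimethylsilyl)oxy]-6-methylheptan-2-yl]-2,2,9-trimethyl-6,7,8,9-tetrahydronaphtho[1,2-d][1,3]dioxole-4-carboxylic acid, via 4-lithiated tetrahydronaphthodioxole 23 (not isolated)
Conditions: s-BuLi, TMEDA, THF, −78 °C; CO2 (g), −78 °C to rt; 1 M HCl to pH 3, 0 °C
Reagents that add atoms: carbon dioxide O=C=O; sec-butyllithium CCC(C)[Li] (Li in 23 only)
Why: Directed ortho-metalation and carboxylation: C6 is the only free ring position ortho to a dioxole oxygen (C5 has no directing neighbour), so the carboxyl group should enter regiospecifically.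

Step 13
Reactants: 24 the bis-silyl acid
Product: 25 (6S,9R)-6-[(2S,6S)-1,7-dihydroxy-6-methylheptan-2-yl]-2,2,9-trimethyl-6,7,8,9-tetrahydronaphtho[1,2-d][1,3]dioxole-4-carboxylic acid
Conditions: HF·pyridine, pyridine, THF, 0 °C to rt
Reagents that add atoms: none
Why: Fluoride-driven cleavage of both primary silyl ethers under buffered conditions to which the catechol acetonide and the carboxylic acid are inert.

Step 14
Reactants: 25 the diol acid
Product: 27 (6S,9R)-6-[(2S,6S)-1,7-bis(acetyloxy)-6-methylheptan-2-yl]-2,2,9-trimethyl-6,7,8,9-tetrahydronaphtho[1,2-d][1,3]dioxole-4-carboxylic acid, via mixed acetic aryl-carboxylic anhydride 26 (not isolated)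
Conditions: Ac2O, pyridine, DMAP (cat.), CH2Cl2, 0 °C to rt; then H2O/THF, rt
Reagents that add atoms: acetic anhydride CC(=O)OC(C)=O
Why: DMAP-catalysed acetylation of both primary alcohols; the mixed anhydride formed at the aryl carboxyl group should be hydrolysed in the aqueous stage because anhydrides are far more labile than alkyl acetates.

Step 15
Reactants: 27 the diacetate acetonide acid
Product: 28 (5R,8S)-8-[(2S,6S)-1,7-bis(acetyloxy)-6-methylheptan-2-yl]-3,4-dihydroxy-5-methyl-5,6,7,8-tetrahydronaphthalene-2-carboxylic acid (target)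
Conditions: TFA/H2O (9:1), degassed, 0 °C to rt
Reagents that add atoms: none
Why: Acid hydrolysis of the catechol isopropylidene ketal, a standard deprotection under which primary acetates and the aryl carboxylic acid are stable, should release the target.

Compound list
1 | 2,2-dimethyl-1,3-benzodioxole | CC1(C)Oc2ccccc2O1 | starting material
2 | 4-lithio-2,2-dimethyl-1,3-benzodioxole | [Li]c1cccc2OC(C)(C)Oc12 | intermediate
3 | lithium (2,2-dimethyl-1,3-benzodioxol-4-yl)triisopropoxyborate | [Li+].CC(C)O[B-](OC(C)C)(OC(C)C)c1cccc2OC(C)(C)Oc12 | intermediate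
4 | (2,2-dimethyl-1,3-benzodioxol-4-yl)boronic acid | OB(O)c1cccc2OC(C)(C)Oc12 | intermediate
5 | (Z)-pent-3-en-1-ol | C/C=C\CCO | starting material
6 | (R)-4-(2,2-dimethyl-1,3-benzodioxol-4-yl)pentanal | O=CCC[C@@H](C)c1cccc2OC(C)(C)Oc12 | intermediate
7 | methyl (R)-3-hydroxy-2-methylpropanoate | C[C@H](CO)C(=O)OC | starting material
8 | methyl (R)-3-[(tert-butyldimethylsilyl)oxy]-2-methylpropanoate | C[C@H](CO[Si](C)(C)C(C)(C)C)C(=O)OC | intermediate
9 | (R)-3-[(tert-butyldimethylsilyl)oxy]-2-methylpropanal | C[C@H](CO[Si](C)(C)C(C)(C)C)C=O | intermediate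
10 | (3-carboxypropyl)triphenylphosphonium bromide | OC(=O)CCC[P+](c1ccccc1)(c1ccccc1)c1ccccc1.[Br-] | starting material
11 | sodium 4-(triphenylphosphoranylidene)butanoate (carboxylate ylide) | [Na+].[O-]C(=O)CCC=P(c1ccccc1)(c1ccccc1)c1ccccc1 | intermediate
12 | (S,Z)-7-[(tert-butyldimethylsilyl)oxy]-6-methylhept-4-enoic acid | CC(C)(C)[Si](C)(C)OC[C@@H](C)/C=C\CCC(=O)O | intermediate
13 | (S)-7-[(tert-butyldimethylsilyl)oxy]-6-methylheptanoic acid | CC(C)(C)[Si](C)(C)OC[C@@H](C)CCCCC(=O)O | intermediate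
14 | (S)-4-benzyl-1,3-oxazolidin-2-one | O=C1N[C@@H](Cc2ccccc2)CO1 | starting material
15 | (S)-7-[(tert-butyldimethylsilyl)oxy]-6-methylheptanoic pivalic anhydride | CC(C)(C)[Si](C)(C)OC[C@@H](C)CCCCC(=O)OC(=O)C(C)(C)C | intermediate
16 | (S)-4-benzyl-3-[(S)-7-[(tert-butyldimethylsilyl)oxy]-6-methylheptanoyl]-1,3-oxazolidin-2-one | CC(C)(C)[Si](C)(C)OC[C@@H](C)CCCCC(=O)N1[C@@H](Cc2ccccc2)COC1=O | intermediate
17 | Z-dibutylboron enolate of 16 | CCCCB(CCCC)O/C(=C\CCC[C@H](C)CO[Si](C)(C)C(C)(C)C)N1[C@@H](Cc2ccccc2)COC1=O | intermediate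
18 | (S)-4-benzyl-3-[(2S,3R,6R)-2-[(S)-5-[(tert-butyldimethylsilyl)oxy]-4-methylpentyl]-6-(2,2-dimethyl-1,3-benzodioxol-4-yl)-3-hydroxyheptanoyl]-1,3-oxazolidin-2-one | CC(C)(C)[Si](C)(C)OC[C@@H](C)CCC[C@H](C(=O)N1[C@@H](Cc2ccccc2)COC1=O)[C@H](O)CC[C@@H](C)c1cccc2OC(C)(C)Oc12 | intermediate
19 | (2R,3R,6R)-2-[(S)-5-[(tert-butyldimethylsilyl)oxy]-4-methylpentyl]-6-(2,2-dimethyl-1,3-benzodioxol-4-yl)heptane-1,3-diol | CC(C)(C)[Si](C)(C)OC[C@@H](C)CCC[C@H](CO)[C@H](O)CC[C@@H](C)c1cccc2OC(C)(C)Oc12 | intermediate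
20 | (2R,3R,6R)-2-[(S)-5-[(tert-butyldimethylsilyl)oxy]-4-methylpentyl]-6-(2,2-dimethyl-1,3-benzodioxol-4-yl)-3-hydroxyheptyl 4-methylbenzenesulfonate | CC(C)(C)[Si](C)(C)OC[C@@H](C)CCC[C@H](COS(=O)(=O)c1ccc(C)cc1)[C@H](O)CC[C@@H](C)c1cccc2OC(C)(C)Oc12 | intermediate
21 | (2R,3R)-2-[(R)-3-(2,2-dimethyl-1,3-benzodioxol-4-yl)butyl]-3-[(S)-5-[(tert-butyldimethylsilyl)oxy]-4-methylpentyl]oxetane (cis) | CC(C)(C)[Si](C)(C)OC[C@@H](C)CCC[C@@H]1CO[C@@H]1CC[C@@H](C)c1cccc2OC(C)(C)Oc12 | intermediate
22 | (6S,9R)-6-[(2S,6S)-1,7-bis[(tert-butyldimethylsilyl)oxy]-6-methylheptan-2-yl]-2,2,9-trimethyl-6,7,8,9-tetrahydronaphtho[1,2-d][1,3]dioxole | CC(C)(C)[Si](C)(C)OC[C@@H](C)CCC[C@H](CO[Si](C)(C)C(C)(C)C)[C@@H]1CC[C@@H](C)c2c1ccc3OC(C)(C)Oc23 | intermediate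
23 | 4-lithio derivative of 22 | CC(C)(C)[Si](C)(C)OC[C@@H](C)CCC[C@H](CO[Si](C)(C)C(C)(C)C)[C@@H]1CC[C@@H](C)c2c1cc([Li])c3OC(C)(C)Oc23 | intermediate
24 | (6S,9R)-6-[(2S,6S)-1,7-bis[(tert-butyldimethylsilyl)oxy]-6-methylheptan-2-yl]-2,2,9-trimethyl-6,7,8,9-tetrahydronaphtho[1,2-d][1,3]dioxole-4-carboxylic acid | CC(C)(C)[Si](C)(C)OC[C@@H](C)CCC[C@H](CO[Si](C)(C)C(C)(C)C)[C@@H]1CC[C@@H](C)c2c1cc(C(=O)O)c3OC(C)(C)Oc23 | intermediate
25 | (6S,9R)-6-[(2S,6S)-1,7-dihydroxy-6-methylheptan-2-yl]-2,2,9-trimethyl-6,7,8,9-tetrahydronaphtho[1,2-d][1,3]dioxole-4-carboxylic acid | OC[C@@H](C)CCC[C@H](CO)[C@@H]1CC[C@@H](C)c2c1cc(C(=O)O)c3OC(C)(C)Oc23 | intermediate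
26 | acetic (6S,9R)-6-[(2S,6S)-1,7-bis(acetyloxy)-6-methylheptan-2-yl]-2,2,9-trimethyl-6,7,8,9-tetrahydronaphtho[1,2-d][1,3]dioxole-4-carboxylic anhydride | CC(=O)OC[C@@H](C)CCC[C@H](COC(C)=O)[C@@H]1CC[C@@H](C)c2c1cc(C(=O)OC(C)=O)c3OC(C)(C)Oc23 | intermediate
27 | (6S,9R)-6-[(2S,6S)-1,7-bis(acetyloxy)-6-methylheptan-2-yl]-2,2,9-trimethyl-6,7,8,9-tetrahydronaphtho[1,2-d][1,3]dioxole-4-carboxylic acid | CC(=O)OC[C@@H](C)CCC[C@H](COC(C)=O)[C@@H]1CC[C@@H](C)c2c1cc(C(=O)O)c3OC(C)(C)Oc23 | intermediate
28 | (5R,8S)-8-[(2S,6S)-1,7-bis(acetyloxy)-6-methylheptan-2-yl]-3,4-dihydroxy-5-methyl-5,6,7,8-tetrahydronaphthalene-2-carboxylic acid | CC(=O)OC[C@@H](C)CCC[C@H](COC(C)=O)[C@@H]1CC[C@@H](C)c2c1cc(C(=O)O)c(O)c2O | target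

Total step count: 15. Longest linear sequence: 13 steps (steps 3 to 15); the aryl branch (steps 1 and 2) joins at step 8.

Steps most likely to fail

Step 11 (proposed new method). The activated oxetane may ionise with hydride shift or elimination instead of being captured by the arene, the arene may attack through its ipso carbon with a following alkyl shift, or the opening may simply be too slow. The fallback sets out from diol 19 and uses known chemistry. Selective silylation of the primary hydroxyl (TBSCl, imidazole, DMF, 0 °C) would give (2R,3R,6R)-1-[(tert-butyldimethylsilyl)oxy]-2-[(S)-5-[(tert-butyldimethylsilyl)oxy]-4-methylpentyl]-6-(2,2-dimethyl-1,3-benzodioxol-4-yl)heptan-3-ol F1. Mesylation (MsCl, Et3N, CH2Cl2, −20 °C) would give (2R,3R,6R)-1-[(tert-butyldimethylsilyl)oxy]-2-[(S)-5-[(tert-butyldimethylsilyl)oxy]-4-methylpentyl]-6-(2,2-dimethyl-1,3-benzodioxol-4-yl)heptan-3-yl methanesulfonate F2. Warming F2 in (CF3)2CHOH with 2,6-lutidine should bring about the known SN2-type intramolecular Friedel–Crafts alkylation of a secondary sulfonate, with inversion at C4. The fallback comes back to the route at 22 and makes the oxetane closure of step 10 unnecessary as well.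

Step 2. Migratory insertion may show poor site selectivity with the electron-rich, ortho-substituted aryl group (arylation at the nearer alkene carbon), the enantioselectivity may be low, or the boronic acid may protodeboronate. The fallback sets out from boronic acid 4. Hayashi–Miyaura conjugate addition to isopropyl (E)-but-2-enoate (Rh(acac)(C2H4)2, (S)-BINAP, dioxane/H2O, 100 °C; the BINAP antipode is the one that delivers the aryl group to the face giving 3R) would give isopropyl (R)-3-(2,2-dimethyl-1,3-benzodioxol-4-yl)butanoate F3. Reduction with i-Bu2AlH at −78 °C would give (R)-3-(2,2-dimethyl-1,3-benzodioxol-4-yl)butanal F4. Wittig methoxymethylenation (Ph3P=CHOMe from (methoxymethyl)triphenylphosphonium chloride and KOt-Bu, THF, 0 °C) would give the enol ether (R)-4-(5-methoxypent-4-en-2-yl)-2,2-dimethyl-1,3-benzodioxole F5 as an E/Z mixture. Hydrolysis with dilute aqueous HCl in THF comes back to the route at 6.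

Step 5. The α-branched aldehyde may partly epimerise under the basic ylide conditions, and the double bond may migrate towards C15 during step 6; either would erode the remote stereocentre in a way that is hard to correct later. The fallback sets out from ester 8 and avoids both the aldehyde and the alkene. LiBH4 reduction would give (S)-3-[(tert-butyldimethylsilyl)oxy]-2-methylpropan-1-ol F6. Treatment with I2, PPh3 and imidazole would give tert-butyl[(R)-3-iodo-2-methylpropoxy]dimethylsilane F7. Alkyl–alkyl Negishi coupling with commercial (4-ethoxy-4-oxobutyl)zinc bromide (Pd2(dba)3, tricyclopentylphosphine, N-methylimidazole, THF/NMP, 80 °C) would give ethyl (S)-7-[(tert-butyldimethylsilyl)oxy]-6-methylheptanoate F8. Hydrolysis with LiOH comes back to the route at acid 13.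

Further compounds
F1 | step 11 | (2R,3R,6R)-1-[(tert-butyldimethylsilyl)oxy]-2-[(S)-5-[(tert-butyldimethylsilyl)oxy]-4-methylpentyl]-6-(2,2-dimethyl-1,3-benzodioxol-4-yl)heptan-3-ol | CC(C)(C)[Si](C)(C)OC[C@@H](C)CCC[C@H](CO[Si](C)(C)C(C)(C)C)[C@H](O)CC[C@@H](C)c1cccc2OC(C)(C)Oc12
F2 | step 11 | (2R,3R,6R)-1-[(tert-butyldimethylsilyl)oxy]-2-[(S)-5-[(tert-butyldimethylsilyl)oxy]-4-methylpentyl]-6-(2,2-dimethyl-1,3-benzodioxol-4-yl)heptan-3-yl methanesulfonate | CC(C)(C)[Si](C)(C)OC[C@@H](C)CCC[C@H](CO[Si](C)(C)C(C)(C)C)[C@H](OS(C)(=O)=O)CC[C@@H](C)c1cccc2OC(C)(C)Oc12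
F3 | step 2 | isopropyl (R)-3-(2,2-dimethyl-1,3-benzodioxol-4-yl)butanoate | CC(C)OC(=O)C[C@@H](C)c1cccc2OC(C)(C)Oc12
F4 | step 2 | (R)-3-(2,2-dimethyl-1,3-benzodioxol-4-yl)butanal | O=CC[C@@H](C)c1cccc2OC(C)(C)Oc12
F5 | step 2 | (R)-4-(5-methoxypent-4-en-2-yl)-2,2-dimethyl-1,3-benzodioxole (E/Z mixture) | COC=CC[C@@H](C)c1cccc2OC(C)(C)Oc12
F6 | step 5 | (S)-3-[(tert-butyldimethylsilyl)oxy]-2-methylpropan-1-ol | C[C@H](CO[Si](C)(C)C(C)(C)C)CO
F7 | step 5 | tert-butyl[(R)-3-iodo-2-methylpropoxy]dimethylsilane | C[C@H](CO[Si](C)(C)C(C)(C)C)CI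
F8 | step 5 | ethyl (S)-7-[(tert-butyldimethylsilyl)oxy]-6-methylheptanoate | CC(C)(C)[Si](C)(C)OC[C@@H](C)CCCCC(=O)OCC
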